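**Strategy**

The diarylmethane is cut between its benzylic CH2 and C1 of the 4-hydroxyphenyl ring (ring C). The route exploits that this CH2 sits on the resorcinol ring (ring A) between C–OH and C–OMe: carried as a formyl carbon, it first directs chelation-controlled removal of exactly one flanking O-methyl group, then becomes, through its N-tosylhydrazone, a diazo carbon that inserts into the C–B bond of a para-oxygenated arylboronic acid. One metal-free operation forms the CH–aryl bond, removes the carbonyl oxygen and fixes the para pattern through the boron position. The precursor is a salicylaldehyde bearing the bibenzyl arm, itself assembled by a B-alkyl Suzuki coupling.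

Key step: step 3

Remark: the target has no stereocenter, so none has to be set. Compounds 1, 2, 3, 6, 9 and 10 are taken as purchased. Ring B is the 3-methoxyphenyl ring.

**Route**

Step 1
Reactants: 1 3-vinylanisole (1-ethenyl-3-methoxybenzene); 2 9-borabicyclo[3.3.1]nonane (9-BBN); 3 4-bromo-2,6-dimethoxybenzaldehyde
Product: 5 2,6-dimethoxy-4-[2-(3-methoxyphenyl)ethyl]benzaldehyde, via alkylborane 4 (not isolated)
Conditions: 1 (1.3 equiv), 2 (1.2 equiv, 0.5 M in THF), 0 °C to rt; then 3 (1.0 equiv), Pd(dppf)Cl2 (3 mol%), 3 M aq K3PO4, DMF, 60 °C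
Reagents that add atoms: none
Why: Anti-Markovnikov hydroboration puts boron on the terminal carbon of the styrene, and the B-alkyl Suzuki–Miyaura coupling should then transfer the primary alkyl group to the aryl bromide, whose C–Br bond para to the formyl group adds readily to Pd(0); dppf suppresses β-hydride elimination, and the alkene is kept in slight excess over B–H so that no hydride remains to reduce the aldehyde.

Step 2
Reactants: 5 2,6-dimethoxy-4-[2-(3-methoxyphenyl)ethyl]benzaldehyde; 6 boron trichloride
Product: 8 2-hydroxy-6-methoxy-4-[2-(3-methoxyphenyl)ethyl]benzaldehyde, via boron chelate 7 (not isolated)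
Conditions: 6 (1.2 equiv, 1 M in CH2Cl2), CH2Cl2, −78 to 0 °C; then H2O
Reagents that add atoms: none
Why: Chelation-controlled Lewis-acid ether cleavage: BCl3 bound to the formyl oxygen activates only an ortho methoxy group for chloride attack at its methyl carbon, the six-membered O–B–O chelate 7 then protects the second ortho methoxy group, and the isolated anisole ether of ring B should not react with BCl3 at or below 0 °C.

Step 3
Reactants: 8 2-hydroxy-6-methoxy-4-[2-(3-methoxyphenyl)ethyl]benzaldehyde; 9 p-toluenesulfonohydrazide; 10 [4-(tetrahydro-2H-pyran-2-yloxy)phenyl]boronic acid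
Product: 15 IN0509 (2-[(4-hydroxyphenyl)methyl]-3-methoxy-5-[2-(3-methoxyphenyl)ethyl]phenol), via N-tosylhydrazone 11 (not isolated), via aryldiazomethane 12 (not isolated), via benzylic boronic acid 13 (not isolated), via THP ether 14 (not isolated)
Conditions: 9 (1.05 equiv), 1,4-dioxane, 80 °C; then 10 (2.0 equiv), K2CO3 (3.5 equiv), 110 °C; then 2 M aq HCl to pH 1, rt
Reagents that add atoms: none
Why: Condensation gives N-tosylhydrazone 11, from which K2CO3 expels p-toluenesulfinate (Bamford–Stevens reaction) to leave the electron-rich aryldiazomethane 12; its nucleophilic carbon adds to the vacant boron orbital of 10, the aryl group shifts from boron to carbon with loss of N2 to form the CH–aryl bond, the doubly benzylic boronic acid 13 is protodeboronated to the CH2 group, and the acidic finish removes the THP acetal of 14. The closest known reaction type is the metal-free reductive coupling of aldehyde N-tosylhydrazones with arylboronic acids (Barluenga–Valdés coupling), which is established for benzaldehyde-derived hydrazones and electron-rich arylboronic acids. No ring is closed and no stereocenter survives: the boron-bearing carbon of 13 and the acetal carbon of the THP group are formed without control and both vanish within the step. The step needs C–B insertion to outrun O–H insertion of phenols into the diazo compound, and it needs attachment exclusively para to the ring-C oxygen. The first is secured by masking the only unhindered phenol as its THP ether and by the excess of 10, while the ring-A hydroxyl is held in a hydrogen bond to the hydrazone nitrogen; the second is fixed by the position of boron in 10, which a Friedel–Crafts benzylation of phenol could not guarantee.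

**Compound list**

1 | 3-vinylanisole (1-ethenyl-3-methoxybenzene) | COc1cccc(C=C)c1 | starting material
2 | 9-borabicyclo[3.3.1]nonane (9-BBN) | B1C2CCCC1CCC2 | starting material
3 | 4-bromo-2,6-dimethoxybenzaldehyde | COc1cc(Br)cc(OC)c1C=O | starting material
4 | 9-[2-(3-methoxyphenyl)ethyl]-9-borabicyclo[3.3.1]nonane (not isolated) | COc1cccc(CCB2C3CCCC2CCC3)c1 | intermediate
5 | 2,6-dimethoxy-4-[2-(3-methoxyphenyl)ethyl]benzaldehyde | COc1cccc(CCc2cc(OC)c(C=O)c(OC)c2)c1 | intermediate
6 | boron trichloride | ClB(Cl)Cl | starting material
7 | 2-formyl-3-methoxy-5-[2-(3-methoxyphenyl)ethyl]phenyl dichloroborinate, carbonyl-chelated (not isolated) | COc1cccc(CCc2cc(OB(Cl)Cl)c(C=O)c(OC)c2)c1 | intermediate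
8 | 2-hydroxy-6-methoxy-4-[2-(3-methoxyphenyl)ethyl]benzaldehyde | COc1cccc(CCc2cc(O)c(C=O)c(OC)c2)c1 | intermediate
9 | p-toluenesulfonohydrazide | Cc1ccc(cc1)S(=O)(=O)NN | starting material
10 | [4-(tetrahydro-2H-pyran-2-yloxy)phenyl]boronic acid (racemic) | OB(O)c1ccc(OC2CCCCO2)cc1 | starting material
11 | (E)-N'-{2-hydroxy-6-methoxy-4-[2-(3-methoxyphenyl)ethyl]benzylidene}-4-methylbenzenesulfonohydrazide (not isolated) | COc1cccc(CCc2cc(O)c(/C=N/NS(=O)(=O)c3ccc(C)cc3)c(OC)c2)c1 | intermediate
12 | 2-(diazomethyl)-3-methoxy-5-[2-(3-methoxyphenyl)ethyl]phenol (not isolated) | COc1cccc(CCc2cc(O)c(C=[N+]=[N-])c(OC)c2)c1 | intermediate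
13 | ({2-hydroxy-6-methoxy-4-[2-(3-methoxyphenyl)ethyl]phenyl}[4-(tetrahydro-2H-pyran-2-yloxy)phenyl]methyl)boronic acid, mixture of stereoisomers (not isolated) | COc1cccc(CCc2cc(O)c(C(B(O)O)c3ccc(OC4CCCCO4)cc3)c(OC)c2)c1 | intermediate
14 | 3-methoxy-5-[2-(3-methoxyphenyl)ethyl]-2-{[4-(tetrahydro-2H-pyran-2-yloxy)phenyl]methyl}phenol, racemic (not isolated) | COc1cccc(CCc2cc(O)c(Cc3ccc(OC4CCCCO4)cc3)c(OC)c2)c1 | intermediate
15 | IN0509, 2-[(4-hydroxyphenyl)methyl]-3-methoxy-5-[2-(3-methoxyphenyl)ethyl]phenol | COc1cccc(CCc2cc(O)c(Cc3ccc(O)cc3)c(OC)c2)c1 | target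

**Step count**

Total step count: 3. Longest linear sequence: 3 steps (3 → 5 → 8 → 15).

**Steps most likely to fail**

1. Step 3 (key step). A phenolic O–H may insert into the diazo compound, or O-benzylate after proton transfer to the diazo carbon, in place of the C–B insertion. In particular, the ring-A hydroxyl may protonate its own diazo carbon and open a quinone-methide-type pathway that is captured unselectively. Protodeboronation of the benzylic boron intermediate may also be incomplete, or the intermediate may be oxidised in air.
Fallback, from 8 to 15: polar addition followed by reductive removal of the carbinol oxygen. Aldehyde 8 would be treated with purchased 4-(benzyloxy)phenylmagnesium bromide (Br[Mg]c1ccc(OCc2ccccc2)cc1; 2.5 equiv, THF, 0 °C to rt, the first equivalent being consumed by the phenol). This should give the diaryl carbinol [4-(benzyloxy)phenyl]{2-hydroxy-6-methoxy-4-[2-(3-methoxyphenyl)ethyl]phenyl}methanol F1. Hydrogenolysis (H2, Pd/C, EtOAc–AcOH, rt) should then cleave the doubly benzylic C–OH bond and the benzyl ether in one operation and return the route at 15.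

2. Step 1. Residual borane may reduce the formyl group. Slow alkyl transfer from boron to palladium may allow β-hydride elimination or protodeboronation of the alkyl group and hydrodebromination of the arene.
Fallback, from 3 to 5: the two-carbon link is made at the alkyne level. Sonogashira coupling of 3 with purchased 1-ethynyl-3-methoxybenzene (COc1cccc(C#C)c1; Pd(PPh3)2Cl2, CuI, Et3N, THF, 50 °C) should give the diarylalkyne 2,6-dimethoxy-4-[(3-methoxyphenyl)ethynyl]benzaldehyde F2. Hydrogenation over Pd/C poisoned with diphenyl sulfide (H2, 1 atm, EtOAc) should saturate the triple bond without touching the formyl group and rejoin the route at 5.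

3. Step 2. A second methyl group may be lost on warming or long exposure, the ring-B ether may be cleaved, or conversion may stop early and leave mixtures that are hard to separate.
Fallback, from 4 to 8: the oxygen pattern is differentiated from the start and the formyl group is introduced last, so no ether cleavage has to be selective. Purchased 3-bromo-5-methoxyphenol (Oc1cc(Br)cc(OC)c1) would be protected (MOMCl, iPr2NEt, CH2Cl2) as 1-bromo-3-methoxy-5-(methoxymethoxy)benzene F3. B-alkyl Suzuki coupling of F3 with alkylborane 4 under the conditions of step 1 should give 1-methoxy-3-(methoxymethoxy)-5-[2-(3-methoxyphenyl)ethyl]benzene F4. Cooperative directed ortho-metalation (n-BuLi, TMEDA, THF, 0 °C) should lithiate the carbon between the two oxygen substituents to give {2-methoxy-6-(methoxymethoxy)-4-[2-(3-methoxyphenyl)ethyl]phenyl}lithium F5. Quenching with DMF and then water should give 2-methoxy-6-(methoxymethoxy)-4-[2-(3-methoxyphenyl)ethyl]benzaldehyde F6. Aqueous HCl in THF should remove the MOM group and rejoin the route at 8.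

**Further compounds**

F1 | step 3 | [4-(benzyloxy)phenyl]{2-hydroxy-6-methoxy-4-[2-(3-methoxyphenyl)ethyl]phenyl}methanol (racemic) | COc1cccc(CCc2cc(O)c(C(O)c3ccc(OCc4ccccc4)cc3)c(OC)c2)c1
F2 | step 1 | 2,6-dimethoxy-4-[(3-methoxyphenyl)ethynyl]benzaldehyde | COc1cccc(C#Cc2cc(OC)c(C=O)c(OC)c2)c1
F3 | step 2 | 1-bromo-3-methoxy-5-(methoxymethoxy)benzene | COCOc1cc(Br)cc(OC)c1
F4 | step 2 | 1-methoxy-3-(methoxymethoxy)-5-[2-(3-methoxyphenyl)ethyl]benzene | COCOc1cc(CCc2cccc(OC)c2)cc(OC)c1
F5 | step 2 | {2-methoxy-6-(methoxymethoxy)-4-[2-(3-methoxyphenyl)ethyl]phenyl}lithium | [Li]c1c(OC)cc(CCc2cccc(OC)c2)cc1OCOC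
F6 | step 2 | 2-methoxy-6-(methoxymethoxy)-4-[2-(3-methoxyphenyl)ethyl]benzaldehyde | COCOc1cc(CCc2cccc(OC)c2)cc(OC)c1C=O
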